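## Retrosynthetic overview
- **Feature:** ring A (C4a–C5–C6–C7–C8–C8a, chromene numbering) shares C4a–C8a with the dimethylpyran ring B. Four of its carbons are already loaded: C4a bears C4, C8a bears the ring oxygen O1, C8 the prenyl group, C7 the arylethyl chain. Only C5(OH) and C6(H) are missing.
- **Key disconnection:** C4a–C5 and C6–C7. Ring A is built from the diene C4a=C8a–C8=C7 of the 3-acyl-2-pyrone 18 and the two carbons of ethoxyacetylene 19, and the lactone bridge C5(=O)–O6 leaves as carbon dioxide. O1 sits on C8a before the arene exists.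
- **After ring A:** the C5 ethyl ether, peri to the C4 ketone, is cleaved by chelation. The ketone then becomes the C3=C4 alkene and the silyl ether is removed.
- **Before ring A:** 18 comes from 4-hydroxy-2-pyrone 12 by C3 acylation and acid-catalysed oxa-Michael closure of ring B. That acid would also close the same hydroxyl onto a neighbouring prenyl group, so C8 carries allyl until ring B is shut and is then made prenyl by cross-metathesis. Pyrone 12 comes from methyl acetoacetate by γ-allylation, γ-acylation with Weinreb amide 4 and lactonisation.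
- **Ring order:** 2-pyrone, then ring B, then ring A (the pyrone ring is consumed). The phenol ring is bought.

Key step: step 9

Remark: the target has no stereocentre; 10, 11, 20 and 24 carry transient stereocentres, are handled as racemates or mixtures and are written without configuration; the pyrano[4,3-b]pyran locants of 16 and 18 (O1, C2, C3, C4, C4a, C5, O6, C7, C8, C8a; the fusion is also written pyrano[3,2-c]pyran) fall on the same atoms as the chromane locants.

## Route

Step 1
Reactants: 1 3-(4-hydroxyphenyl)propanoic acid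
Product: 3 3-(4-hydroxyphenyl)-N-methoxy-N-methylpropanamide, via acylimidazole 2 (not isolated)
Conditions: CDI (1.05 equiv), CH2Cl2, 0 °C to rt; then MeNHOMe·HCl (1.3 equiv), rt
Reagents that add atoms: N,O-dimethylhydroxylamine hydrochloride, CNOC.Cl; 1,1'-carbonyldiimidazole, O=C(n1ccnc1)n1ccnc1 (imidazolyl group of 2 only)
Why: Carbonyldiimidazole amide coupling, in which the carboxylic acid is activated ahead of the much less reactive phenol and the acylimidazole is opened by the hydroxylamine nitrogen to give the Weinreb amide.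

Step 2
Reactants: 3 3-(4-hydroxyphenyl)-N-methoxy-N-methylpropanamide
Product: 4 N-methoxy-N-methyl-3-[4-(triisopropylsilyloxy)phenyl]propanamide
Conditions: TIPSCl (1.2 equiv), imidazole (2.5 equiv), DMF, rt
Reagents that add atoms: triisopropylsilyl chloride, CC(C)[Si](Cl)(C(C)C)C(C)C
Why: Imidazole-promoted phenol silylation installs a bulky aryl silyl ether that should stand amide bases, dilute trifluoroacetic acid and cold BCl3, and removes the acidic OH that would quench the dianion of step 4 and add to the ynol ether of step 9.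

Step 3
Reactants: 5 methyl acetoacetate; 6 allyl bromide
Product: 8 methyl 3-oxohept-6-enoate, via sodium lithium dianion 7 (not isolated)
Conditions: NaH (1.1 equiv), THF, 0 °C; n-BuLi (1.05 equiv), 0 °C; 6 (1.0 equiv), 0 °C to rt; 1 M HCl
Reagents that add atoms: sodium hydride, [Na+].[H-]; n-butyllithium, [Li]CCCC (counter-ions of 7 only)
Why: γ-Alkylation of a β-keto ester dianion, in which the last-formed and most basic terminal carbanion displaces the allylic bromide by SN2 while the α-carbon stays masked as the enolate.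

Step 4
Reactants: 8 methyl 3-oxohept-6-enoate; 4 N-methoxy-N-methyl-3-[4-(triisopropylsilyloxy)phenyl]propanamide
Product: 11 methyl 4-allyl-3,5-dioxo-7-[4-(triisopropylsilyloxy)phenyl]heptanoate, via dilithium dianion 9 (not isolated), via hemiaminal dilithium salt 10 (not isolated)
Conditions: LiN(iPr)2 (LDA, 2.2 equiv), THF, −78 to 0 °C; 4 (0.9 equiv), −78 to 0 °C; cold 1 M HCl
Reagents that add atoms: lithium diisopropylamide, [Li+].CC(C)[N-]C(C)C (lithium of 9 and 10 only)
Why: Claisen-type γ-acylation of the β-keto ester dianion with a Weinreb amide, whose chelated tetrahedral adduct 10 lasts until the quench, so the acidic tricarbonyl product cannot protonate unreacted dianion and no second addition occurs.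

Step 5
Reactants: 11 methyl 4-allyl-3,5-dioxo-7-[4-(triisopropylsilyloxy)phenyl]heptanoate
Product: 12 5-allyl-4-hydroxy-6-{2-[4-(triisopropylsilyloxy)phenyl]ethyl}-2H-pyran-2-one
Conditions: DBU (1.5 equiv), toluene, 60 °C; 1 M HCl
Reagents that add atoms: none
Why: Base-induced enol lactonisation of a 3,5-dioxo ester, in which the C5 enolate oxygen attacks the ester and methanol is lost, and the allyl CH2 on the non-acidifying pyrone C5 position should not be isomerised.

Step 6
Reactants: 12 5-allyl-4-hydroxy-6-{2-[4-(triisopropylsilyloxy)phenyl]ethyl}-2H-pyran-2-one; 13 3-methylbut-2-enoic acid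
Product: 15 5-allyl-4-hydroxy-3-(3-methylbut-2-enoyl)-6-{2-[4-(triisopropylsilyloxy)phenyl]ethyl}-2H-pyran-2-one, via enol ester 14 (not isolated)
Conditions: 13 (1.1 equiv), DCC (1.2 equiv), DMAP (0.5 equiv), toluene, rt then 60 °C
Reagents that add atoms: none
Why: Carbodiimide O-acylation followed by DMAP-catalysed O-to-C acyl transfer (Fries-type rearrangement of a 4-acyloxy-2-pyrone) places the acyl group on C3, the only free nucleophilic carbon, without acid, and any deconjugated acyl isomer should return to the conjugated enone in the acidic tricarbonyl product.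

Step 7
Reactants: 15 5-allyl-4-hydroxy-3-(3-methylbut-2-enoyl)-6-{2-[4-(triisopropylsilyloxy)phenyl]ethyl}-2H-pyran-2-one
Product: 16 8-allyl-2,2-dimethyl-7-{2-[4-(triisopropylsilyloxy)phenyl]ethyl}-2,3-dihydro-4H,5H-pyrano[4,3-b]pyran-4,5-dione
Conditions: TFA–CH2Cl2 (1:3), 0 °C to rt
Reagents that add atoms: none
Why: Acid-catalysed 6-endo-trig intramolecular oxa-Michael addition, in which protonation of the chelated enone puts tertiary-cation character on the CMe2 carbon and the C4 hydroxyl closes on it to the thermodynamically preferred 2-pyrone isomer, while the monosubstituted allyl alkene (unlike a prenyl group, which the same hydroxyl would capture) should not be protonated by dilute acid at room temperature.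

Step 8
Reactants: 16 8-allyl-2,2-dimethyl-7-{2-[4-(triisopropylsilyloxy)phenyl]ethyl}-2,3-dihydro-4H,5H-pyrano[4,3-b]pyran-4,5-dione; 17 2-methylbut-2-ene
Product: 18 2,2-dimethyl-8-(3-methylbut-2-enyl)-7-{2-[4-(triisopropylsilyloxy)phenyl]ethyl}-2,3-dihydro-4H,5H-pyrano[4,3-b]pyran-4,5-dione
Conditions: second-generation Grubbs catalyst (5 mol%), 17 (co-solvent, large excess), CH2Cl2, sealed tube, 40 °C
Reagents that add atoms: none
Why: Olefin cross-metathesis of a terminal alkene with excess 2-methylbut-2-ene is the standard allyl-to-prenyl exchange, driven by loss of propene, and the trisubstituted product alkene and the ring double bonds are inert to the catalyst.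

Step 9
Reactants: 18 2,2-dimethyl-8-(3-methylbut-2-enyl)-7-{2-[4-(triisopropylsilyloxy)phenyl]ethyl}-2,3-dihydro-4H,5H-pyrano[4,3-b]pyran-4,5-dione; 19 ethoxyacetylene
Product: 21 5-ethoxy-2,2-dimethyl-8-(3-methylbut-2-enyl)-7-{2-[4-(triisopropylsilyloxy)phenyl]ethyl}chroman-4-one, via bridged lactone 20 (not isolated)
Conditions: 19 (10 equiv, about 50 wt% in hexanes, added in three portions), Yb(fod)3 (10 mol%), toluene, sealed tube, 85 °C
Reagents that add atoms: none
Why: Proposed new method: the C4 ketone and the C5 lactone carbonyl both sit on C4a and should bind Yb(fod)3 as a six-membered chelate, lowering the LUMO of the diene C4a=C8a–C8=C7 enough to offset the donor O1 on C8a, so that the ynol ether engages it in an asynchronous inverse-electron-demand [4+2] in which the terminal CH of 19 leads at C7 and the ethoxy-bearing carbon follows at C4a. The 2-oxabicyclo[2.2.2]octadienone 20 then expels carbon dioxide by retro-[4+2] at the bath temperature, so ring A is closed by intermolecular cycloaddition (new bonds C4a–C5 and C6–C7) and becomes aromatic by cycloreversion without an oxidant. The closest known reaction type is the benzannulation of 3-carbonyl-5,6-dialkyl-2-pyrones with ketene acetals, enol ethers and ynamines, also under lanthanide catalysis; an ynol ether on a fully substituted, ring-fused 4-alkoxy-3-acyl-2-pyrone has not been shown. The two bridgehead stereocentres of 20 (C4a and C7, racemic) vanish with the carbon dioxide, so nothing stereochemical has to be controlled. The selectivity needed is regiochemical: the largest LUMO coefficient lies at C7, the vinylogous acceptor terminus of both carbonyl groups, and the largest HOMO coefficient at the unsubstituted alkyne carbon, and that small CH is also the end that fits next to the arylethyl and prenyl groups, which places OEt on C5 peri to the ketone. Holding the bath below the retro-ene threshold of 19 and feeding it in portions protects the dienophile, there is no OH left to add to it, and the hindered, weakly donating prenyl alkene should not compete.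

Step 10
Reactants: 21 5-ethoxy-2,2-dimethyl-8-(3-methylbut-2-enyl)-7-{2-[4-(triisopropylsilyloxy)phenyl]ethyl}chroman-4-one
Product: 23 5-hydroxy-2,2-dimethyl-8-(3-methylbut-2-enyl)-7-{2-[4-(triisopropylsilyloxy)phenyl]ethyl}chroman-4-one, via dichloroboron chelate 22 (not isolated)
Conditions: BCl3 (1.5 equiv, 1 M in CH2Cl2), CH2Cl2, −78 to 0 °C; poured into cold aq NaHCO3
Reagents that add atoms: boron trichloride, ClB(Cl)Cl (boron and chlorine of 22 only)
Why: Chelation-assisted aryl ether cleavage, in which BCl3 bridges the C4 ketone and the peri C5 ether oxygen and chloride removes the ethyl group by SN2, while the silyl ether and O1 lack such a chelate, no free hydroxyl lies ortho to the prenyl group, and the basic quench keeps HCl away from the alkene.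

Step 11
Reactants: 23 5-hydroxy-2,2-dimethyl-8-(3-methylbut-2-enyl)-7-{2-[4-(triisopropylsilyloxy)phenyl]ethyl}chroman-4-one
Product: 25 2,2-dimethyl-8-(3-methylbut-2-enyl)-7-{2-[4-(triisopropylsilyloxy)phenyl]ethyl}-2H-chromen-5-ol, via chroman-4-ol 24 (not isolated)
Conditions: NaBH4 (3 equiv), THF–MeOH (4:1), 0 °C to rt; aq NH4Cl, extraction; crude 24, PPTS (10 mol%), toluene, 60 °C
Reagents that add atoms: none
Why: Borohydride 1,2-reduction gives the racemic benzylic alcohol 24, whose C4 cation is stabilised by both ortho oxygens (O1 through C8a and the C5 hydroxyl, an o-quinone methide after proton loss), so E1 dehydration to the conjugated C3=C4 alkene should run with a pyridinium salt too weak to protonate the prenyl alkene or cleave the silyl ether.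

Step 12
Reactants: 25 2,2-dimethyl-8-(3-methylbut-2-enyl)-7-{2-[4-(triisopropylsilyloxy)phenyl]ethyl}-2H-chromen-5-ol
Product: 26 7-[2-(4-hydroxyphenyl)ethyl]-2,2-dimethyl-8-(3-methylbut-2-enyl)-2H-chromen-5-ol (target)
Conditions: Bu4NF (1.1 equiv), AcOH (1.1 equiv), THF, 0 °C
Reagents that add atoms: none
Why: Fluoride desilylation driven by Si–F bond formation, buffered with acetic acid so that the electron-rich phenoxides are not left exposed, under conditions to which the chromene and prenyl alkenes are inert.

## Compound list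
1 | 3-(4-hydroxyphenyl)propanoic acid | OC(=O)CCc1ccc(O)cc1 | starting material
2 | 1-[3-(4-hydroxyphenyl)propanoyl]imidazole | O=C(CCc1ccc(O)cc1)n1ccnc1 | intermediate
3 | 3-(4-hydroxyphenyl)-N-methoxy-N-methylpropanamide | CON(C)C(=O)CCc1ccc(O)cc1 | intermediate
4 | N-methoxy-N-methyl-3-[4-(triisopropylsilyloxy)phenyl]propanamide | CON(C)C(=O)CCc1ccc(O[Si](C(C)C)(C(C)C)C(C)C)cc1 | intermediate
5 | methyl acetoacetate | COC(=O)CC(C)=O | starting material
6 | allyl bromide | C=CCBr | starting material
7 | sodium lithium dianion (bis-enolate) of methyl acetoacetate | [Na+].[Li+].COC([O-])=CC([O-])=C | intermediate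
8 | methyl 3-oxohept-6-enoate | COC(=O)CC(=O)CCC=C | intermediate
9 | dilithium dianion (bis-enolate) of methyl 3-oxohept-6-enoate | [Li+].[Li+].COC([O-])=CC([O-])=CCC=C | intermediate
10 | dilithium salt of the tetrahedral N-methoxy-N-methyl hemiaminal adduct of 9 and 4 (mixture of diastereomers) | [Li+].[Li+].COC(=O)C=C([O-])C(CC=C)C([O-])(CCc1ccc(O[Si](C(C)C)(C(C)C)C(C)C)cc1)N(C)OC | intermediate
11 | methyl 4-allyl-3,5-dioxo-7-[4-(triisopropylsilyloxy)phenyl]heptanoate (racemic and labile at C4, largely enolised) | COC(=O)CC(=O)C(CC=C)C(=O)CCc1ccc(O[Si](C(C)C)(C(C)C)C(C)C)cc1 | intermediate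
12 | 5-allyl-4-hydroxy-6-{2-[4-(triisopropylsilyloxy)phenyl]ethyl}-2H-pyran-2-one | O=C1C=C(O)C(CC=C)=C(CCc2ccc(O[Si](C(C)C)(C(C)C)C(C)C)cc2)O1 | intermediate
13 | 3-methylbut-2-enoic acid | CC(C)=CC(O)=O | starting material
14 | 5-allyl-2-oxo-6-{2-[4-(triisopropylsilyloxy)phenyl]ethyl}-2H-pyran-4-yl 3-methylbut-2-enoate (enol ester) | CC(C)=CC(=O)OC1=CC(=O)OC(CCc2ccc(O[Si](C(C)C)(C(C)C)C(C)C)cc2)=C1CC=C | intermediate
15 | 5-allyl-4-hydroxy-3-(3-methylbut-2-enoyl)-6-{2-[4-(triisopropylsilyloxy)phenyl]ethyl}-2H-pyran-2-one | CC(C)=CC(=O)C1=C(O)C(CC=C)=C(CCc2ccc(O[Si](C(C)C)(C(C)C)C(C)C)cc2)OC1=O | intermediate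
16 | 8-allyl-2,2-dimethyl-7-{2-[4-(triisopropylsilyloxy)phenyl]ethyl}-2,3-dihydro-4H,5H-pyrano[4,3-b]pyran-4,5-dione | O=C1OC(CCc3ccc(O[Si](C(C)C)(C(C)C)C(C)C)cc3)=C(CC=C)C2=C1C(=O)CC(C)(C)O2 | intermediate
17 | 2-methylbut-2-ene | CC=C(C)C | starting material
18 | 2,2-dimethyl-8-(3-methylbut-2-enyl)-7-{2-[4-(triisopropylsilyloxy)phenyl]ethyl}-2,3-dihydro-4H,5H-pyrano[4,3-b]pyran-4,5-dione (key-step precursor) | O=C1OC(CCc3ccc(O[Si](C(C)C)(C(C)C)C(C)C)cc3)=C(CC=C(C)C)C2=C1C(=O)CC(C)(C)O2 | intermediate
19 | ethoxyacetylene | CCOC#C | starting material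
20 | bridged cycloadduct, a 2-oxabicyclo[2.2.2]octa-5,7-dien-3-one: the lactone bridge C5(=O)–O6 spans C4a and C7, the new CH=C(OEt) bridge joins C7 to C4a, ring B stays fused at C4a–C8a (racemic) | O=C1OC2(CCc4ccc(O[Si](C(C)C)(C(C)C)C(C)C)cc4)C=C(OCC)C1(C(=O)CC(C)(C)O3)C3=C2CC=C(C)C | intermediate
21 | 5-ethoxy-2,2-dimethyl-8-(3-methylbut-2-enyl)-7-{2-[4-(triisopropylsilyloxy)phenyl]ethyl}chroman-4-one (key-step product) | CCOc1cc(CCc3ccc(O[Si](C(C)C)(C(C)C)C(C)C)cc3)c(CC=C(C)C)c2OC(C)(C)CC(=O)c12 | intermediate
22 | C5 aryloxydichloroborane of 23, chelated to the C4 ketone (dative bond not drawn) | ClB(Cl)Oc1cc(CCc3ccc(O[Si](C(C)C)(C(C)C)C(C)C)cc3)c(CC=C(C)C)c2OC(C)(C)CC(=O)c12 | intermediate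
23 | 5-hydroxy-2,2-dimethyl-8-(3-methylbut-2-enyl)-7-{2-[4-(triisopropylsilyloxy)phenyl]ethyl}chroman-4-one | Oc1cc(CCc3ccc(O[Si](C(C)C)(C(C)C)C(C)C)cc3)c(CC=C(C)C)c2OC(C)(C)CC(=O)c12 | intermediate
24 | 2,2-dimethyl-8-(3-methylbut-2-enyl)-7-{2-[4-(triisopropylsilyloxy)phenyl]ethyl}chromane-4,5-diol (racemic at C4) | Oc1cc(CCc3ccc(O[Si](C(C)C)(C(C)C)C(C)C)cc3)c(CC=C(C)C)c2OC(C)(C)CC(O)c12 | intermediate
25 | 2,2-dimethyl-8-(3-methylbut-2-enyl)-7-{2-[4-(triisopropylsilyloxy)phenyl]ethyl}-2H-chromen-5-ol | Oc1cc(CCc3ccc(O[Si](C(C)C)(C(C)C)C(C)C)cc3)c(CC=C(C)C)c2OC(C)(C)C=Cc12 | intermediate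
26 | 7-[2-(4-hydroxyphenyl)ethyl]-2,2-dimethyl-8-(3-methylbut-2-enyl)-2H-chromen-5-ol | CC(C)=CCc1c(CCc2ccc(O)cc2)cc(O)c2c1OC(C)(C)C=C2 | target

## Step count and risks
Total steps: 12. Longest linear sequence: 11 steps (1, 2, 4, 5, 6, 7, 8, 9, 10, 11, 12).

**Step 9 (key step).**
- Risk: the donor O1 on C8a and the two alkyl groups on C7 and C8 may leave the diene too sluggish below the temperature at which the ynol ether fragments by retro-ene reaction. The Lewis acid may also oligomerise the ynol ether, so the dienophile could be used up before cycloaddition.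
- Fallback: it sets out from 18 and forms the same two bonds with an alkene dienophile in place of the alkyne. The reagent is 1,1-diethoxyethene (C=C(OCC)OCC, excess) in toluene in a sealed tube at 110 to 140 °C, without Lewis acid.
- Basis: this is the established ketene-acetal benzannulation of 3-carbonyl-5,6-dialkyl-2-pyrones. The acetal is the stronger nucleophile and tolerates the higher temperature.
- Course: cycloaddition should give the bridged lactone acetal F1, which loses carbon dioxide to the 5,5-diethoxy-5,6-dihydrochroman-4-one F2. Loss of ethanol from F2, spontaneous or with a trace of PPTS, aromatises ring A and comes back to the route at 21.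

**Step 4.**
- Risk: acylation at the secondary γ-carbon of the allylated dianion may be slow, so proton transfer and recovery of both partners take over.
- Fallback: it replaces acylation by aldol addition and oxidation. It sets out from 4, which iBu2AlH in THF at −78 °C should reduce to 3-[4-(triisopropylsilyloxy)phenyl]propanal F3.
- Course: addition of F3 to dianion 9 at −78 °C should give methyl 4-allyl-5-hydroxy-3-oxo-7-[4-(triisopropylsilyloxy)phenyl]heptanoate F4 as a mixture of diastereomers. Dess–Martin periodinane in CH2Cl2 oxidises the carbinol, and the sequence comes back at 11.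

**Step 11.**
- Risk: the hydrogen-bonded, phenoxide-deactivated ketone may reduce slowly. The o-hydroxybenzyl alcohol may also ionise to its o-quinone methide while hydride is still present, which leads to over-reduction to the chromane, or it may oligomerise during dehydration.
- Fallback: it masks the C5 hydroxyl first. It sets out from 23, which TBSOTf and 2,6-lutidine in CH2Cl2 should convert into the 5-(tert-butyldimethylsilyloxy)chroman-4-one F5.
- Course: iBu2AlH in toluene at −78 °C gives the 5-silyloxychroman-4-ol F6, and PPTS in toluene at 60 °C dehydrates it to the bis-silylated chromene F7. Bu4NF (2.2 equiv) with AcOH in THF removes both silyl groups, and the sequence comes back at 26.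

## Further compounds
F1 | step 9 | bridged lactone acetal, the 2-oxabicyclo[2.2.2]oct-7-en-3-one from 18 and 1,1-diethoxyethene, CH2 on C7 and C(OEt)2 on C4a (racemic) | O=C1OC2(CCc4ccc(O[Si](C(C)C)(C(C)C)C(C)C)cc4)CC(OCC)(OCC)C1(C(=O)CC(C)(C)O3)C3=C2CC=C(C)C
F2 | step 9 | 5,5-diethoxy-2,2-dimethyl-8-(3-methylbut-2-enyl)-7-{2-[4-(triisopropylsilyloxy)phenyl]ethyl}-5,6-dihydrochroman-4-one | CCOC1(OCC)CC(CCc3ccc(O[Si](C(C)C)(C(C)C)C(C)C)cc3)=C(CC=C(C)C)C2=C1C(=O)CC(C)(C)O2
F3 | step 4 | 3-[4-(triisopropylsilyloxy)phenyl]propanal | O=CCCc1ccc(O[Si](C(C)C)(C(C)C)C(C)C)cc1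
F4 | step 4 | methyl 4-allyl-5-hydroxy-3-oxo-7-[4-(triisopropylsilyloxy)phenyl]heptanoate (mixture of diastereomers) | COC(=O)CC(=O)C(CC=C)C(O)CCc1ccc(O[Si](C(C)C)(C(C)C)C(C)C)cc1
F5 | step 11 | 5-(tert-butyldimethylsilyloxy)-2,2-dimethyl-8-(3-methylbut-2-enyl)-7-{2-[4-(triisopropylsilyloxy)phenyl]ethyl}chroman-4-one | CC(C)(C)[Si](C)(C)Oc1cc(CCc3ccc(O[Si](C(C)C)(C(C)C)C(C)C)cc3)c(CC=C(C)C)c2OC(C)(C)CC(=O)c12
F6 | step 11 | 5-(tert-butyldimethylsilyloxy)-2,2-dimethyl-8-(3-methylbut-2-enyl)-7-{2-[4-(triisopropylsilyloxy)phenyl]ethyl}chroman-4-ol (racemic) | CC(C)(C)[Si](C)(C)Oc1cc(CCc3ccc(O[Si](C(C)C)(C(C)C)C(C)C)cc3)c(CC=C(C)C)c2OC(C)(C)CC(O)c12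
F7 | step 11 | 5-(tert-butyldimethylsilyloxy)-2,2-dimethyl-8-(3-methylbut-2-enyl)-7-{2-[4-(triisopropylsilyloxy)phenyl]ethyl}-2H-chromene | CC(C)(C)[Si](C)(C)Oc1cc(CCc3ccc(O[Si](C(C)C)(C(C)C)C(C)C)cc3)c(CC=C(C)C)c2OC(C)(C)C=Cc12
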